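Per mole of starting material charged, a cost in partner can be reckoned, and the next run is chosen among the three charges below by that cost.

    intermediate B → target (k1 = 6.2 × 10⁻⁵ s⁻¹)
    starting material + partner → intermediate A (k2 = 0.0051 M⁻¹ s⁻¹)
    starting material + target ⇌ idle adduct, settled at all times (K3 = 6.1 M⁻¹)
    partner + intermediate A → intermediate B (k4 = 8.1 × 10⁻⁴ M⁻¹ s⁻¹)
    starting material + partner → side product (k5 = 0.0048 M⁻¹ s⁻¹)

common to all: partner 0.285 M; time 1.0 h
- birch: starting material 0.030 M
- ash: starting material 0.10 M
- maple: starting material 0.30 M

1. [target] (only what is free in solution) at the end for birch, ash, maple, in this order
2. how the row runs (falls, then rises / falls all the way / rises all the way / hardly changes / rises, then falls)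

- a species is counted by the starting material in it: one idle adduct counts as two
- amounts and yields of target count idle adduct too
- in an amount of target, one idle adduct counts as one target
- the concentration of target that is asked is that of its free form alone
- "hardly changes" means that all values lie within two and a half points (for a concentration: within two and a half percent of the largest)
- run time (birch): 1.0 h

Either branch takes one partner per starting material, and the share of starting material that goes to intermediate A (the selectivity between the branches) takes a second partner later. With partner as charged, starting material has a mean life of 0.0985 h and intermediate A one of 1.20 h, so starting material reacts well ahead of intermediate A. The reckoning therefore works with the fraction of partner left and not with the target made.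

share to intermediate A = k2/(k2+k5) = 0.515

partner per starting material = 1.52

largest charge the partner covers = 0.188 M

The partner bill is the partner that one starting material costs once it has reached side product or intermediate B. Paid in full, it leaves 84.1% of the partner in birch and 46.8% in ash.

Once each starting material has taken its one partner, the fraction of partner left is 0.895 in birch and 0.649 in ash, while the same subtraction gives −0.0526 in maple. Intermediate A moves on in step with that fraction, so free target should follow charge times fraction, and ash should give 2.42 times birch. The reckoning stops at maple, whose charge stands above the covered charge, while that of ash stands below it. The next run is therefore the ash charge, with partner unchanged.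

The forecast gives 7.800 × 10⁻⁴ M, 0.00183 M and 0.00145 M, a row that rises, then falls, and calls target “a lag-limited tail of a consecutive chain”.

The flask gives 7.86 × 10⁻⁴ M, 0.00200 M and 0.00145 M, a row that rises, then falls and turns at a starting material concentration of 0.17 M; ash stands at 2.54 times birch, against the reckoned 2.42.

In birch after 1.00 h, intermediate B is made 3.90 times faster than it is used up, net, and it stands at 22.2% of the charge against 2.62% for target. After 10.0 h, birch holds 84.1% of its partner against the 84.1% the bill leaves, ash holds 47.1% against 46.8%, and maple, charged above what the partner covers, has 0% of its partner with 9.68% of its starting material still there unbound.

The constants are assumed, and the outcome is calculated.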